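**Strategy.** Ring A of the dihydrobenzofuran carries the ring oxygen O1 on C7a directly beside the hydroxyl on C7. This 1,2-dioxygen pattern is read as the footprint of a C7–C7a aryne. In one operation, fluorine-directed lithiation, loss of LiF, 5-exo addition of a tethered lithium alkoxide at C7a and borylation–oxidation of the resulting C7 anion close the dihydrofuran ring and install the phenol. The precursor is an open-chain syn-(1R,2S) 1,2-diaryl-1,3-propanediol from an Evans aldol reaction. It has a free benzylic alcohol, a trityl-protected primary alcohol and a 2-fluoroaryl ring carrying the acetal-masked aldehyde para to fluorine.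

Key step: step 8

Assumption: ring positions follow benzofuran numbering (O1, C2, C3, C3a, C4–C7, C7a); ring A is the benzo ring of the core and ring B the dimethoxyphenyl ring; reagents without a number are commercial.

Design remarks on the aryne precursor 16:
- The (R)-4-benzyl auxiliary is required. It gives the (2R,3R) syn aldol, hence the (1R,2S) diol. Because the ring closure keeps the carbinol C–O bond, the syn pair becomes the trans-(2R,3S) ring of the target.
- The primary oxygen is capped as a trityl ether. Under the basic cyclisation conditions a silyl group could shift from the primary to the secondary oxygen. The freed primary alkoxide is equally well placed for 5-exo capture of the aryne and would give a constitutional isomer. Trityl cannot migrate, and it leaves in the same acid step as the acetal.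
- The aldehyde is masked as a 5,5-dimethyl-1,3-dioxane. A five-membered acetal can fragment with loss of ethylene once its C–H is removed by an alkyllithium; the six-membered one cannot.
- The arylacetic unit is made as an ethyl ester, so the acid is freed by saponification and the acetal never meets strong acid.

**Route**

Step 1
Reactants: 1 3-bromo-4-fluorobenzaldehyde
Product: 2 2-(3-bromo-4-fluorophenyl)-5,5-dimethyl-1,3-dioxane
Conditions: 2,2-dimethylpropane-1,3-diol, TsOH·H2O (cat.), toluene, reflux, Dean–Stark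
Reagents that add atoms: 2,2-dimethylpropane-1,3-diol, OCC(C)(C)CO
Why: Acid-catalysed acetalisation with azeotropic removal of water should go to completion and gives a six-membered acetal that is stable to the zinc enolate, hydride and alkyllithium reagents used later.

Step 2
Reactants: 2 2-(3-bromo-4-fluorophenyl)-5,5-dimethyl-1,3-dioxane; 3 ethyl bromoacetate
Product: 5 ethyl 2-[5-(5,5-dimethyl-1,3-dioxan-2-yl)-2-fluorophenyl]acetate, via zinc reagent 4 (not isolated)
Conditions: Zn dust, TMSCl (cat.), 3, THF, 40 °C; then 2, Pd2(dba)3 (1 mol%), XPhos (4 mol%), THF, 65 °C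
Reagents that add atoms: none
Why: Negishi-type coupling of a Reformatsky reagent (α-arylation of a zinc ester enolate): oxidative addition of the aryl bromide to zerovalent palladium, transmetalation from zinc and reductive elimination should form the aryl–CH2 bond under neutral conditions that leave the C–F bond and the acetal alone.

Step 3
Reactants: 5 ethyl 2-[5-(5,5-dimethyl-1,3-dioxan-2-yl)-2-fluorophenyl]acetate
Product: 7 2-[5-(5,5-dimethyl-1,3-dioxan-2-yl)-2-fluorophenyl]acetic acid, via lithium carboxylate 6 (not isolated)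
Conditions: LiOH·H2O, THF/MeOH/H2O, rt; then 10% aq citric acid to pH 4–5, 0 °C
Reagents that add atoms: lithium hydroxide, [Li+].[OH-]
Why: Ester saponification (acyl addition–elimination) is orthogonal to the base-stable acetal, and brief cold acidification with a weak acid should protonate the carboxylate without hydrolysing the acetal.

Step 4
Reactants: 7 2-[5-(5,5-dimethyl-1,3-dioxan-2-yl)-2-fluorophenyl]acetic acid; 8 (R)-4-benzyl-1,3-oxazolidin-2-one
Product: 10 (4R)-4-benzyl-3-{2-[5-(5,5-dimethyl-1,3-dioxan-2-yl)-2-fluorophenyl]acetyl}-1,3-oxazolidin-2-one, via mixed pivalic anhydride 9 (not isolated)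
Conditions: PivCl, Et3N, THF, −20 °C; then LiCl, 8, −20 °C → rt
Reagents that add atoms: none
Why: N-Acylation of the oxazolidinone through the mixed pivalic anhydride under LiCl/Et3N activation should be selective for the less hindered arylacetyl carbonyl.

Step 5
Reactants: 10 (4R)-4-benzyl-3-{2-[5-(5,5-dimethyl-1,3-dioxan-2-yl)-2-fluorophenyl]acetyl}-1,3-oxazolidin-2-one; 11 3,4-dimethoxybenzaldehyde
Product: 14 (4R)-4-benzyl-3-{(2R,3R)-3-(3,4-dimethoxyphenyl)-2-[5-(5,5-dimethyl-1,3-dioxan-2-yl)-2-fluorophenyl]-3-hydroxypropanoyl}-1,3-oxazolidin-2-one, via boron Z-enolate 12 (not isolated), via boron aldolate 13 (not isolated)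
Conditions: Bu2BOTf (1.1 equiv), i-Pr2NEt, CH2Cl2, −78 → 0 °C; 11, −78 → 0 °C; then pH 7 phosphate buffer, MeOH, 30% H2O2, 0 °C
Reagents that add atoms: none
Why: Evans syn-aldol reaction: soft enolisation gives the Z boron enolate, which should add to the aldehyde through a closed Zimmerman–Traxler chair on the face away from the benzyl group of the (R)-auxiliary, setting both new stereocentres as the (2R,3R) syn pair, and the buffered peroxide work-up releases the adduct from boron.

Step 6
Reactants: 14 (4R)-4-benzyl-3-{(2R,3R)-3-(3,4-dimethoxyphenyl)-2-[5-(5,5-dimethyl-1,3-dioxan-2-yl)-2-fluorophenyl]-3-hydroxypropanoyl}-1,3-oxazolidin-2-one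
Product: 15 (1R,2S)-1-(3,4-dimethoxyphenyl)-2-[5-(5,5-dimethyl-1,3-dioxan-2-yl)-2-fluorophenyl]propane-1,3-diol
Conditions: LiBH4 (2 equiv), H2O (1 equiv), THF/Et2O, 0 °C
Reagents that add atoms: none
Why: Reductive cleavage of the imide by LiBH4 (hydride addition to the exocyclic carbonyl, then reduction of the released aldehyde) should give the 1,3-diol and the recoverable auxiliary without touching either stereocentre; the descriptor of the aryl-bearing carbon becomes S only because the CIP ranking of its substituents changes.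

Step 7
Reactants: 15 (1R,2S)-1-(3,4-dimethoxyphenyl)-2-[5-(5,5-dimethyl-1,3-dioxan-2-yl)-2-fluorophenyl]propane-1,3-diol
Product: 16 (1R,2S)-1-(3,4-dimethoxyphenyl)-2-[5-(5,5-dimethyl-1,3-dioxan-2-yl)-2-fluorophenyl]-3-(trityloxy)propan-1-ol
Conditions: TrCl (1.15 equiv), Et3N, DMAP (cat.), CH2Cl2, rt
Reagents that add atoms: trityl chloride, ClC(c1ccccc1)(c1ccccc1)c1ccccc1
Why: Tritylation is an SN1-type transfer of the bulky trityl cation and should therefore be selective for the primary over the hindered secondary benzylic hydroxyl.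

Step 8
Reactants: 16 (1R,2S)-1-(3,4-dimethoxyphenyl)-2-[5-(5,5-dimethyl-1,3-dioxan-2-yl)-2-fluorophenyl]-3-(trityloxy)propan-1-ol
Product: 22 (2R,3S)-2-(3,4-dimethoxyphenyl)-5-(5,5-dimethyl-1,3-dioxan-2-yl)-3-[(trityloxy)methyl]-2,3-dihydro-1-benzofuran-7-ol, via lithium alkoxide 17 (not isolated), via dilithio fluoroarene 18 (not isolated), via aryne alkoxide 19 (not isolated), via 7-lithio dihydrobenzofuran 20 (not isolated), via lithium aryltrimethoxyborate 21 (not isolated)
Conditions: n-BuLi (1.05 equiv), THF (0.02 M), −78 °C; s-BuLi (1.1 equiv), −78 °C, 1.5 h; warm to −20 °C, 1 h; B(OMe)3 (3 equiv), −78 °C → rt; then 30% H2O2, 2 M NaOH, 0 °C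
Reagents that add atoms: hydrogen peroxide, OO
Why: n-BuLi forms lithium alkoxide 17 and s-BuLi then removes the only ring proton next to fluorine (future C7) to give 18; on warming, 18 loses LiF to aryne 19, the tethered alkoxide adds to the nearer aryne carbon (future C7a) to give the 7-lithio compound 20, and borate capture (21) followed by peroxide-induced 1,2-shift of the aryl group from boron to oxygen gives the phenol. The closest known reaction type is the anionic cyclisation of arynes generated from ortho-lithiated fluoroarenes that carry a tethered nucleophile, with electrophilic quench of the new aryllithium, joined to the standard aryllithium–borate–peroxide phenol synthesis. The dihydrofuran ring closes in a 5-exo-dig mode on the in-plane aryne bond; attack at the far carbon is excluded by the three-atom tether. No stereocentre is formed, and because the C2–O bond of the carbinol and the C3–C3a bond are never broken, the syn (1R,2S) pair of 16 is carried over with retention as the trans (2R,3S) ring. The step needs lithiation at one site only, which the acidifying fluorine secures at −78 °C in THF without diamine (sites next to the methoxy groups or the acetal are lithiated far more slowly), and it needs the secondary alkoxide to be the only nucleophile at hand, which is secured by the non-migrating trityl ether on the primary oxygen, by using up the alkyllithium before warming and by high dilution.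

Step 9
Reactants: 22 (2R,3S)-2-(3,4-dimethoxyphenyl)-5-(5,5-dimethyl-1,3-dioxan-2-yl)-3-[(trityloxy)methyl]-2,3-dihydro-1-benzofuran-7-ol
Product: 23 (2R,3S)-2-(3,4-dimethoxyphenyl)-7-hydroxy-3-(hydroxymethyl)-2,3-dihydro-1-benzofuran-5-carbaldehyde
Conditions: AcOH/H2O (4:1), 45 °C
Reagents that add atoms: water, O
Why: Acid-catalysed hydrolysis should remove both acid-labile groups at once (SN1 cleavage of the trityl ether and hydrolysis of the aryl acetal, which is activated by the para ring oxygen), and aqueous AcOH is mild enough that the benzylic C2–O1 ether should survive.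

Step 10
Reactants: 23 (2R,3S)-2-(3,4-dimethoxyphenyl)-7-hydroxy-3-(hydroxymethyl)-2,3-dihydro-1-benzofuran-5-carbaldehyde; 24 malonic acid
Product: 26 (2E)-3-[(2R,3S)-2-(3,4-dimethoxyphenyl)-7-hydroxy-3-(hydroxymethyl)-2,3-dihydro-1-benzofuran-5-yl]prop-2-enoic acid, via arylidenemalonic acid 25 (not isolated)
Conditions: 24 (3 equiv), pyridine, piperidine (0.1 equiv), 90 °C; dilute HCl work-up
Reagents that add atoms: none
Why: Knoevenagel–Doebner condensation: piperidine-mediated condensation with malonic acid followed by decarboxylation in hot pyridine should give the acrylic acid with E geometry (the favoured isomer of the decarboxylative elimination) and tolerates the free phenol and primary alcohol.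

**Compound list**

1 | 3-bromo-4-fluorobenzaldehyde | O=Cc1ccc(F)c(Br)c1 | starting material
2 | 2-(3-bromo-4-fluorophenyl)-5,5-dimethyl-1,3-dioxane | CC1(C)COC(c2ccc(F)c(Br)c2)OC1 | intermediate
3 | ethyl bromoacetate | CCOC(=O)CBr | starting material
4 | zinc reagent (not isolated): (2-ethoxy-2-oxoethyl)zinc bromide | CCOC(=O)C[Zn]Br | intermediate
5 | ethyl 2-[5-(5,5-dimethyl-1,3-dioxan-2-yl)-2-fluorophenyl]acetate | CCOC(=O)Cc1cc(C2OCC(C)(C)CO2)ccc1F | intermediate
6 | lithium carboxylate (not isolated): lithium 2-[5-(5,5-dimethyl-1,3-dioxan-2-yl)-2-fluorophenyl]acetate | [Li+].[O-]C(=O)Cc1cc(C2OCC(C)(C)CO2)ccc1F | intermediate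
7 | 2-[5-(5,5-dimethyl-1,3-dioxan-2-yl)-2-fluorophenyl]acetic acid | OC(=O)Cc1cc(C2OCC(C)(C)CO2)ccc1F | intermediate
8 | (R)-4-benzyl-1,3-oxazolidin-2-one | O=C1N[C@H](Cc2ccccc2)CO1 | starting material
9 | mixed pivalic anhydride of 7 (not isolated) | CC(C)(C)C(=O)OC(=O)Cc1cc(C2OCC(C)(C)CO2)ccc1F | intermediate
10 | (4R)-4-benzyl-3-{2-[5-(5,5-dimethyl-1,3-dioxan-2-yl)-2-fluorophenyl]acetyl}-1,3-oxazolidin-2-one | O=C(Cc1cc(C2OCC(C)(C)CO2)ccc1F)N1C(=O)OC[C@H]1Cc1ccccc1 | intermediate
11 | 3,4-dimethoxybenzaldehyde | COc1ccc(C=O)cc1OC | starting material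
12 | dibutylboron Z-enolate of 10 (not isolated) | O=C1OC[C@@H](Cc2ccccc2)N1/C(OB(CCCC)CCCC)=C/c1cc(C2OCC(C)(C)CO2)ccc1F | intermediate
13 | dibutylboron aldolate of 14 (not isolated) | COc1ccc([C@H](OB(CCCC)CCCC)[C@H](C(=O)N2C(=O)OC[C@H]2Cc2ccccc2)c2cc(C3OCC(C)(C)CO3)ccc2F)cc1OC | intermediate
14 | (4R)-4-benzyl-3-{(2R,3R)-3-(3,4-dimethoxyphenyl)-2-[5-(5,5-dimethyl-1,3-dioxan-2-yl)-2-fluorophenyl]-3-hydroxypropanoyl}-1,3-oxazolidin-2-one | COc1ccc([C@H](O)[C@H](C(=O)N2C(=O)OC[C@H]2Cc2ccccc2)c2cc(C3OCC(C)(C)CO3)ccc2F)cc1OC | intermediate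
15 | (1R,2S)-1-(3,4-dimethoxyphenyl)-2-[5-(5,5-dimethyl-1,3-dioxan-2-yl)-2-fluorophenyl]propane-1,3-diol | COc1ccc([C@H](O)[C@H](CO)c2cc(C3OCC(C)(C)CO3)ccc2F)cc1OC | intermediate
16 | (1R,2S)-1-(3,4-dimethoxyphenyl)-2-[5-(5,5-dimethyl-1,3-dioxan-2-yl)-2-fluorophenyl]-3-(trityloxy)propan-1-ol | COc1ccc([C@H](O)[C@H](COC(c2ccccc2)(c2ccccc2)c2ccccc2)c2cc(C3OCC(C)(C)CO3)ccc2F)cc1OC | intermediate
17 | lithium alkoxide (not isolated): 16 with O–Li at the benzylic carbinol | COc1ccc([C@H](O[Li])[C@H](COC(c2ccccc2)(c2ccccc2)c2ccccc2)c2cc(C3OCC(C)(C)CO3)ccc2F)cc1OC | intermediate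
18 | dilithio fluoroarene (not isolated): 17 also lithiated at the ring carbon next to fluorine | COc1ccc([C@H](O[Li])[C@H](COC(c2ccccc2)(c2ccccc2)c2ccccc2)c2cc(C3OCC(C)(C)CO3)cc([Li])c2F)cc1OC | intermediate
19 | aryne alkoxide (not isolated): 18 after loss of LiF, triple bond between future C7 and C7a | COc1ccc([C@H](O[Li])[C@H](COC(c2ccccc2)(c2ccccc2)c2ccccc2)C2=CC(C3OCC(C)(C)CO3)=CC#C2)cc1OC | intermediate
20 | 7-lithio dihydrobenzofuran (not isolated): (2R,3S)-2-(3,4-dimethoxyphenyl)-5-(5,5-dimethyl-1,3-dioxan-2-yl)-7-lithio-3-[(trityloxy)methyl]-2,3-dihydro-1-benzofuran | COc1ccc([C@@H]2Oc3c([Li])cc(C4OCC(C)(C)CO4)cc3[C@H]2COC(c5ccccc5)(c5ccccc5)c5ccccc5)cc1OC | intermediate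
21 | lithium aryltrimethoxyborate (not isolated): borate complex of 20 with boron on C7 | [Li+].COc1ccc([C@@H]2Oc3c([B-](OC)(OC)OC)cc(C4OCC(C)(C)CO4)cc3[C@H]2COC(c5ccccc5)(c5ccccc5)c5ccccc5)cc1OC | intermediate
22 | (2R,3S)-2-(3,4-dimethoxyphenyl)-5-(5,5-dimethyl-1,3-dioxan-2-yl)-3-[(trityloxy)methyl]-2,3-dihydro-1-benzofuran-7-ol | COc1ccc([C@@H]2Oc3c(O)cc(C4OCC(C)(C)CO4)cc3[C@H]2COC(c5ccccc5)(c5ccccc5)c5ccccc5)cc1OC | intermediate
23 | (2R,3S)-2-(3,4-dimethoxyphenyl)-7-hydroxy-3-(hydroxymethyl)-2,3-dihydro-1-benzofuran-5-carbaldehyde | COc1ccc([C@@H]2Oc3c(O)cc(C=O)cc3[C@H]2CO)cc1OC | intermediate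
24 | malonic acid | OC(=O)CC(=O)O | starting material
25 | arylidenemalonic acid (not isolated): Knoevenagel adduct of 23 before decarboxylation | COc1ccc([C@@H]2Oc3c(O)cc(C=C(C(=O)O)C(=O)O)cc3[C@H]2CO)cc1OC | intermediate
26 | (2E)-3-[(2R,3S)-2-(3,4-dimethoxyphenyl)-7-hydroxy-3-(hydroxymethyl)-2,3-dihydro-1-benzofuran-5-yl]prop-2-enoic acid | COc1ccc([C@@H]2Oc3c(O)cc(/C=C/C(=O)O)cc3[C@H]2CO)cc1OC | target

Total steps: 10. Longest linear sequence: 10 steps (from 1; compounds 3, 8, 11 and 24 enter along the way).

**Steps most likely to fail**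

Step 8. Three processes may defeat it: lithiation at a site other than the one next to fluorine; consumption of the short-lived aryne by aryllithium or alkyllithium species before the aggregated lithium alkoxide closes the ring; and protonation of the C7 anion before borylation. The fallback avoids the aryne altogether; it sets out from 16 and returns at 22. The same double deprotonation is run but kept at −78 °C and quenched cold with DMF, which should give the ortho-fluoro aldehyde F1. The new formyl group activates the neighbouring C–F bond for addition–elimination, so Cs2CO3 in DMF at 60 °C should close the same O1–C7a bond by intramolecular SNAr, with retention at both stereocentres, to the 7-formyl dihydrobenzofuran F2. Baeyer–Villiger oxidation with mCPBA/NaHCO3 in CH2Cl2 (aryl migration, favoured by the ortho ring oxygen) should give the aryl formate F3, and K2CO3 in MeOH releases phenol 22.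

Step 9. Acid may ionise the benzylic C2–O1 bond (the cation is stabilised by ring B), leading to epimerisation at C2 or ring opening, and the liberated trityl cation may alkylate the electron-rich rings. The fallback uses orthogonal protecting groups; it sets out from 15 and returns at 23. The primary alcohol of 15 is silylated (TIPSCl, imidazole, DMF) to the silyl ether F4, which is taken through the conditions of step 8 to the silyl-protected phenol F5. The risk of a base-induced silyl shift is accepted in this variant and limited by keeping the cyclisation below 0 °C. The acetal alone is then hydrolysed with PPTS in wet acetone to the silyl aldehyde F6, and buffered fluoride (TBAF/AcOH, THF) removes the silyl group to give 23. No trityl cation is formed and only a trace of weak acid is used.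

Step 2. The zinc enolate may form incompletely or self-condense, transmetalation may be slow, and 2 may undergo hydrodebromination. The fallback uses a stabilised enolate in place of an organozinc; it sets out from 2 and returns at 5. Palladium-catalysed arylation of diethyl malonate (Pd(OAc)2, P(t-Bu)3·HBF4, K3PO4, toluene, 80 °C) should give the aryl malonate F7. Krapcho dealkoxycarbonylation (LiCl, wet DMSO, 150 °C; neutral, so the acetal survives) then gives ester 5.

**Further compounds**

F1 | step 8 | (1R,2S)-1-(3,4-dimethoxyphenyl)-2-[5-(5,5-dimethyl-1,3-dioxan-2-yl)-2-fluoro-3-formylphenyl]-3-(trityloxy)propan-1-ol | COc1ccc([C@H](O)[C@H](COC(c2ccccc2)(c2ccccc2)c2ccccc2)c2cc(C3OCC(C)(C)CO3)cc(C=O)c2F)cc1OC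
F2 | step 8 | (2R,3S)-2-(3,4-dimethoxyphenyl)-5-(5,5-dimethyl-1,3-dioxan-2-yl)-3-[(trityloxy)methyl]-2,3-dihydro-1-benzofuran-7-carbaldehyde | COc1ccc([C@@H]2Oc3c(C=O)cc(C4OCC(C)(C)CO4)cc3[C@H]2COC(c5ccccc5)(c5ccccc5)c5ccccc5)cc1OC
F3 | step 8 | (2R,3S)-2-(3,4-dimethoxyphenyl)-5-(5,5-dimethyl-1,3-dioxan-2-yl)-3-[(trityloxy)methyl]-2,3-dihydro-1-benzofuran-7-yl formate | COc1ccc([C@@H]2Oc3c(OC=O)cc(C4OCC(C)(C)CO4)cc3[C@H]2COC(c5ccccc5)(c5ccccc5)c5ccccc5)cc1OC
F4 | step 9 | (1R,2S)-1-(3,4-dimethoxyphenyl)-2-[5-(5,5-dimethyl-1,3-dioxan-2-yl)-2-fluorophenyl]-3-[(triisopropylsilyl)oxy]propan-1-ol | COc1ccc([C@H](O)[C@H](CO[Si](C(C)C)(C(C)C)C(C)C)c2cc(C3OCC(C)(C)CO3)ccc2F)cc1OC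
F5 | step 9 | (2R,3S)-2-(3,4-dimethoxyphenyl)-5-(5,5-dimethyl-1,3-dioxan-2-yl)-3-{[(triisopropylsilyl)oxy]methyl}-2,3-dihydro-1-benzofuran-7-ol | COc1ccc([C@@H]2Oc3c(O)cc(C4OCC(C)(C)CO4)cc3[C@H]2CO[Si](C(C)C)(C(C)C)C(C)C)cc1OC
F6 | step 9 | (2R,3S)-2-(3,4-dimethoxyphenyl)-7-hydroxy-3-{[(triisopropylsilyl)oxy]methyl}-2,3-dihydro-1-benzofuran-5-carbaldehyde | COc1ccc([C@@H]2Oc3c(O)cc(C=O)cc3[C@H]2CO[Si](C(C)C)(C(C)C)C(C)C)cc1OC
F7 | step 2 | diethyl 2-[5-(5,5-dimethyl-1,3-dioxan-2-yl)-2-fluorophenyl]propanedioate | CCOC(=O)C(C(=O)OCC)c1cc(C2OCC(C)(C)CO2)ccc1F
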